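## Analysis of the target

Target **33** is a C20 labdane. Labdane numbering is used throughout: C4 carries C18 and C19, C10 carries C20, C8 carries C17, and C9 carries the chain C11–C16.

- **Ring system.** A trans-fused decalin (rings A and B) carries three five-membered rings: a γ-lactone from C19 to the oxygen on C6, an oxolane (O–C9–C11–C12–C13) spiro at C9, and a butanolide (C13–C14–C15(=O)–O–C16) spiro at C13.
- **Stereocentres.** There are seven: C4, C5, C6, C8, C9, C10 and C13. Six are contiguous on the decalin and five are fully substituted (C4, C8, C9, C10, C13).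
- **Relations.** The 10β-methyl and 5α-hydrogen define the trans fusion. C19, the C6 oxygen and the C8 hydroxyl are all β and axial, syn to C20. The C9 oxygen is α and axial, so the C8 and C9 oxygens are trans-diaxial. C13 is S and remote from the ring stereocentres.
- **Sensitive groups.** The C9–O–C13 ether is β to the C15 carbonyl and can open by retro-oxa-Michael reaction under base. Two lactones compete with any carbonyl addition. The tertiary C8 hydroxyl is a second possible nucleophile toward C13.
- **Difficulty.** The run of quaternary centres C4, C10, C9, C8, the bare C1–C3 segment and the control of C13.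
- **Feature used.** Rings A and B, with quaternary C4 and C10 and oxygen at C8, are the chair–chair fold of one acyclic chain. The C5=C10 (E)-alkene lies between a C3–C4 epoxide and a β-keto ester (C8 ketone, C9 nucleophilic carbon, C11 ester carbon). The oxygenated carbon placed cis to the chain on the epoxide becomes the axial C19.

## Retrosynthetic reasoning

**33 ⇒ 32 (C8–C17).** The methyl group is removed last. While C8 is a ketone it activates C7 for the desaturation that brings the C19 carboxyl onto C6. It also leaves the C9 oxygen as the only hydroxyl able to reach C13. The forward addition must choose the ketone over two lactones and the α face of C8; the syn-axial C20 methyl and C6–O bond on the β face should enforce the latter.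

**32 ⇒ 30 through 31 (C6–O).** The lactone is cut at the C6–O bond because a β-axial carboxyl on C4 sits directly over C6. Dehydrogenation of the ketone toward C7 gives enone **31**, and the acid adds to C6 from the only face it can reach. C6 is set by the tether alone.

**30 ⇒ 29 (O–C13).** The oxolane is opened to a tertiary C9 alcohol and a butenolide. The forward oxa-Michael addition forms the spiro centre C13 reversibly. It is placed while C8 is a ketone and before the C6 lactone exists, so no second hydroxyl competes and no β-acyloxy ketone meets base.

**29 ⇒ 25 through 28, 27, 26 (no skeletal bond).** The butenolide is the oxidised form of a 3-substituted furan (photooxygenation, then hydride reduction of the lactol). One oxidation after desilylation returns C8 to the ketone and raises C19 to the acid. The furan must therefore be converted before C19 is oxidised.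

**25 ⇒ 21 + 23 (C11–C12).** This cut gives a spiro epoxide on C9/C11 and a furylmethyl nucleophile. The bond is made at an unsubstituted CH2 and the tertiary C9 hydroxyl is released in the same step. **23** comes from commercial **22**.

**21 ⇒ 19 ⇒ 18 ⇒ 17 (C9–O).** The epoxide comes from triol **19**, the reduction product of α-hydroxy β-keto ester **18**. The C9–O bond is traced to hydroxylation of the enolate of **17** on the face opposite C20. The ester carbon of **17** is therefore C11.

**17 ⇒ 15 (C3–O).** The C3 hydroxyl of **15** is the footprint of the epoxide that starts the cyclization and fixes the absolute configuration. It is removed by radical deoxygenation.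

**15 ⇒ 14 (C4–C5 and C9–C10).** Both bonds are cut together. This is the only point where both carbocycles, both quaternary carbons C4 and C10 and four stereocentres trace back to an acyclic chain. The stereochemical inputs are an (E)-alkene, the cis placement of the silyloxymethyl group on the epoxide and the epoxide configuration. The forward reaction must open the epoxide at C4, close twice through chairs and finish by C-alkylation of the β-keto ester.

**14 ⇒ 12 + 13 (C6–C7).** The chain is cut between the allylic carbon and the terminal carbon of **13**; the forward step is a dianion alkylation.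

**12 ⇒ 10 ⇒ 8 ⇒ 7 (epoxide).** The epoxide comes from asymmetric epoxidation of (Z)-allylic alcohol **7**. The two chain ends must stay distinguishable, so the geraniol oxygen is carried as an oxidatively removable benzyl-type ether. An ester there would be cleaved by the hydride that makes **7**, leaving two allylic alcohols that the epoxidation catalyst cannot tell apart.

**7 ⇒ 6 ⇒ 4 + 5 ⇒ 1 (C3=C4).** A Z-selective olefination of aldehyde **4** builds the alkene. **4** is geraniol **1** minus its terminal isopropylidene (epoxidation, then glycol cleavage). Direct allylic oxidation of **1** would functionalise the (E)-methyl, which would end equatorial as C18.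

## Alternatives that were turned down

**Alternative 1:** The last C–C bond of the butanolide, C13–C14, is cut. The C16 diazoacetate A2 would be decomposed with Rh2(OAc)4 so that the carbenoid carbon C14 inserts into the tertiary C13–H bond of a pre-formed oxolane. The product A1 is the same compound as **32**.
- For: 1,5-insertion into an ether-activated tertiary C–H bond is the preferred mode and goes with retention. C13 would be fixed stereospecifically. On this point it is stronger than the reversible oxa-Michael closure used here, which relies on thermodynamic preference, separation and re-equilibration.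
- Against: only two skeletal atoms are removed. A2 still holds the decalin, C4 and C10, the C6 lactone, the C9 spiro ether and a C13–H stereocentre that needs its own control. Acceptor-only carbenoids dimerise, and here could form ylides with the oxolane oxygen or the C8 ketone. Two to three extra steps buy one bond.
- In exchange the chosen route makes both carbocycles and four stereocentres in one step and reaches the same penultimate compound.

**Alternative 2:** Ring B is opened at C8–C9 to keto aldehyde A4. A triazolium-derived carbene would turn the C8 aldehyde into its Breslow intermediate, which attacks the C9 ketone to give α-ketol A3.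
- For: one catalytic step gives the C9 tertiary alcohol, the C8 ketone and ring B with the furylethyl chain in place. The reduction, epoxide and re-oxidation steps used here at C8, C9 and C11 would disappear. On functional-group economy around C8/C9 it is stronger.
- Against: the acceptor ketone is attached to the quaternary C10 and is extremely hindered. The aldehyde is β to the C6 lactone oxygen, so the base that generates the carbene can expel the carboxylate or start aldol chemistry. The C9 configuration would rest on a chair preference not clearly favouring the axial hydroxyl. A4 needs C4, C5, C6 and C10 set on a monocycle without the lock of a decalin.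
- The chosen strategy builds exactly these centres from alkene geometry and pays with functional-group steps afterwards.

**Alternative 3:** The C9–O bond is cut with loss of aromaticity. Tetralin phenol A6 carries the complete C13 carbinol–butanolide chain. PhI(OAc)2, or a chiral aryl iodide with mCPBA, would oxidise the C8 phenol, and the C13 hydroxyl would attack the ortho carbon C9 to give spiro dienone A5.
- For: A6 is a flat, convergent precursor. The spiro C9–O bond and the oxolane arise in one step, and C13 is defined beforehand. On convergence and on making the C9 spiro ether directly it is stronger.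
- Against: a tertiary alcohol is a poor partner for the aryl-iodonium intermediate and competes with acetate. Ortho-quinol ethers dimerise by [4+2] addition. C5, C6 and the quaternary C10 with its methyl would then have to be installed on a planar dienone, with facial control from a remote spiro centre and C20 anti to the C9 oxygen.
- The chosen strategy settles C4, C5 and C10 in one stereospecific event and adds C6, C8 and C9 by reactions steered by the rigid trans-decalin.

Key step: step 11

**Remarks on the chemistry (assumptions).**
- The C8 alcohol in **19**–**28** is drawn as the expected 8β epimer; C8 is re-oxidised in step 22, so the route does not depend on it.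
- **3** is racemic at its epoxide carbon and **26** is a mixture at the lactol carbon; both centres are destroyed later.
- **23** stores poorly and is therefore made from commercial **22**.

## Route

Step 1
Reactants: 1 geraniol [(2E)-3,7-dimethylocta-2,6-dien-1-ol]
Product: 2 geranyl 4-methoxybenzyl ether [1-({[(2E)-3,7-dimethylocta-2,6-dien-1-yl]oxy}methyl)-4-methoxybenzene]
Conditions: NaH, 4-methoxybenzyl chloride, n-Bu4NI (cat.), THF/DMF, 0 °C to rt
Reagents that add atoms: 4-methoxybenzyl chloride, COc1ccc(CCl)cc1
Why: Williamson etherification of the primary allylic alkoxide. The benzyl-type ether survives peracid, periodic acid, strong base, i-Bu2AlH and the titanium epoxidation, and is later removed oxidatively without harm to an epoxide or silyl ether.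

Step 2
Reactants: 2 geranyl 4-methoxybenzyl ether
Product: 3 2-[(3E)-5-[(4-methoxybenzyl)oxy]-3-methylpent-3-en-1-yl]-3,3-dimethyloxirane (racemic)
Conditions: mCPBA, NaHCO3, CH2Cl2, 0 °C
Reagents that add atoms: 3-chloroperbenzoic acid, OOC(=O)c1cccc(Cl)c1
Why: Prilezhaev epoxidation. The terminal trisubstituted alkene is the more electron-rich one because the other is deactivated by the allylic ether oxygen; the epoxide is only a handle for cleavage.

Step 3
Reactants: 3 terminal epoxide
Product: 4 (4E)-6-[(4-methoxybenzyl)oxy]-4-methylhex-4-enal
Conditions: H5IO6, THF/H2O, 0 °C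
Reagents that add atoms: none
Why: Periodic acid opens the epoxide to the glycol and cleaves it (Malaprade cleavage) to the aldehyde and acetone. The terminus is removed so that it can be rebuilt with defined geometry.

Step 4
Reactants: 4 aldehyde; 5 methyl 2-[bis(2,2,2-trifluoroethoxy)phosphoryl]propanoate
Product: 6 methyl (2Z,6E)-8-[(4-methoxybenzyl)oxy]-2,6-dimethylocta-2,6-dienoate
Conditions: KN(SiMe3)2, 18-crown-6, THF, −78 °C
Reagents that add atoms: none
Why: Still–Gennari olefination. The electron-poor phosphonate with a dissociated potassium counter-ion eliminates quickly from the kinetic adduct and should give the (Z)-trisubstituted enoate, which places the future C19 carbon cis to the chain.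

Step 5
Reactants: 6 (2Z,6E)-enoate
Product: 7 (2Z,6E)-8-[(4-methoxybenzyl)oxy]-2,6-dimethylocta-2,6-dien-1-ol
Conditions: i-Bu2AlH, CH2Cl2, −78 °C; aq. KNaC4H4O6
Reagents that add atoms: none
Why: 1,2-Reduction of the conjugated ester by the aluminium hydride should give the allylic alcohol without loss of the Z geometry; the ether is inert.

Step 6
Reactants: 7 (Z)-allylic alcohol
Product: 8 [(2R,3S)-3-[(3E)-5-[(4-methoxybenzyl)oxy]-3-methylpent-3-en-1-yl]-2-methyloxiran-2-yl]methanol
Conditions: Ti(OiPr)4 (cat.), D-(−)-diethyl tartrate (cat.), t-BuOOH, 4 Å molecular sieves, CH2Cl2, −20 °C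
Reagents that add atoms: tert-butyl hydroperoxide, CC(C)(C)OO
Why: Sharpless asymmetric epoxidation. Only the allylic alcohol binds to the titanium tartrate, so the remote alkene is untouched. The D-(−)-tartrate is the enantiomer that gives the 2R epoxy alcohol in this series (the natural L-(+)-ester gives 2S); this is the epoxide whose C–O bond at labdane C3 becomes the 3β-hydroxyl and whose opening leads to the natural decalin series.

Step 7
Reactants: 8 epoxy alcohol
Product: 9 tert-butyl{[(2R,3S)-3-[(3E)-5-[(4-methoxybenzyl)oxy]-3-methylpent-3-en-1-yl]-2-methyloxiran-2-yl]methoxy}dimethylsilane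
Conditions: TBSCl, imidazole, CH2Cl2, 0 °C to rt
Reagents that add atoms: tert-butyl(chloro)dimethylsilane, CC(C)(C)[Si](C)(C)Cl
Why: Silylation of the primary alcohol. A bulky, weakly Lewis basic silyl ether should neither chelate the Lewis acid nor take part as a neighbouring group in the cyclization.

Step 8
Reactants: 9 silyl ether
Product: 10 (2E)-5-[(2S,3R)-3-({[tert-butyl(dimethyl)silyl]oxy}methyl)-3-methyloxiran-2-yl]-3-methylpent-2-en-1-ol
Conditions: DDQ, CH2Cl2/aq. phosphate buffer (pH 7), 0 °C
Reagents that add atoms: none
Why: Oxidative cleavage of the 4-methoxybenzyl ether (hydride abstraction to the oxocarbenium ion, then hydrolysis). The buffered medium should spare the trisubstituted epoxide and the silyl ether.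

Step 9
Reactants: 10 allylic alcohol
Product: 12 {[(2R,3S)-3-[(3E)-5-bromo-3-methylpent-3-en-1-yl]-2-methyloxiran-2-yl]methoxy}(tert-butyl)dimethylsilane, via allylic methanesulfonate 11 (not isolated)
Conditions: MsCl, Et3N, THF, −40 °C; then LiBr, THF, 0 °C
Reagents that add atoms: lithium bromide, [Li+].[Br-]
Why: Sulfonylation followed by SN2 displacement with bromide at the primary allylic carbon under neutral conditions. No allylic transposition is expected at this temperature, and the bromide is used without purification.

Step 10
Reactants: 12 allylic bromide; 13 methyl acetoacetate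
Product: 14 methyl (6E)-9-[(2S,3R)-3-({[tert-butyl(dimethyl)silyl]oxy}methyl)-3-methyloxiran-2-yl]-7-methyl-3-oxonon-6-enoate
Conditions: NaH then n-BuLi, THF, 0 °C; then 12, 0 °C; then AcOH
Reagents that add atoms: none
Why: Alkylation of the acetoacetate dianion at its terminal, more basic carbon by SN2 on the allylic bromide, which forms C6–C7 and sets up the β-keto ester. The epoxide is far less electrophilic than the bromide at 0 °C.

Step 11
Reactants: 14 epoxy-alkene β-keto ester
Product: 15 methyl 19-{[tert-butyl(dimethyl)silyl]oxy}-3β-hydroxy-8-oxo-12,13,14,15,16,17-hexanorlabdan-11-oate (trans-decalin; 5α-H; 9α-H; 10β-methyl; CH2OSi on C4 β and axial)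
Conditions: MeAlCl2 (2.5 equiv), CH2Cl2, −78 °C to −40 °C
Reagents that add atoms: none
Why: One equivalent of MeAlCl2 turns the β-keto ester into its chelated aluminium enolate with loss of methane, and a second equivalent binds the epoxide oxygen. The C5=C10 alkene then opens the epoxide at the fully substituted C4 with inversion, forming C4–C5 and ring A by a 6-endo closure through a chair with the C3–O bond equatorial. The developing tertiary cation at C10 is captured antiperiplanar by the enolate carbon C9, forming C9–C10 and ring B by a second 6-endo closure through a chair. The closest known reaction type is the Lewis acid promoted epoxy-polyene cyclization ended by an enol or β-keto ester. C3 is carried over from the Sharpless epoxide; at C4 the inversion places the group that was cis to the chain (CH2OSi) axial and β and the methyl equatorial; anti addition across the (E)-alkene in the chair–chair array gives 10β-methyl and 5α-H; the C9 ester takes the equatorial β position, which is also the thermodynamic one. The step needs opening at C4 and not C3, C- and not O-alkylation, and closure of ring B before the C10 cation loses a proton. The tertiary nature of C4 with backside alkene participation, the ketone oxygen being tied up in the aluminium chelate, and MeAlCl2 acting as a proton sink should secure these.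

Step 12
Reactants: 15 bicyclic hydroxy β-keto ester
Product: 16 methyl 19-{[tert-butyl(dimethyl)silyl]oxy}-3β-[(1H-imidazol-1-ylcarbonothioyl)oxy]-8-oxo-12,13,14,15,16,17-hexanorlabdan-11-oate
Conditions: 1,1'-thiocarbonyldiimidazole, DMAP (cat.), ClCH2CH2Cl, 70 °C
Reagents that add atoms: 1,1'-thiocarbonyldiimidazole, S=C(n1ccnc1)n1ccnc1
Why: Thioacylation of the equatorial secondary C3 hydroxyl, the only alcohol present. The hindered β-keto ester should react more slowly, and any epimerisation at C9 returns to the equatorial ester.

Step 13
Reactants: 16 imidazolyl thiocarbonate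
Product: 17 methyl 19-{[tert-butyl(dimethyl)silyl]oxy}-8-oxo-12,13,14,15,16,17-hexanorlabdan-11-oate
Conditions: Bu3SnH, AIBN (cat.), toluene, 110 °C
Reagents that add atoms: none
Why: Barton–McCombie deoxygenation. The stannyl radical adds to C=S, β-scission gives the secondary C3 radical, and this takes hydrogen from Bu3SnH; C4 is untouched.

Step 14
Reactants: 17 β-keto ester
Product: 18 methyl 19-{[tert-butyl(dimethyl)silyl]oxy}-9α-hydroxy-8-oxo-12,13,14,15,16,17-hexanorlabdan-11-oate
Conditions: KN(SiMe3)2, THF, −78 °C; 3-phenyl-2-(phenylsulfonyl)oxaziridine; then AcOH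
Reagents that add atoms: 3-phenyl-2-(phenylsulfonyl)oxaziridine, O=S(=O)(c1ccccc1)N1OC1c1ccccc1
Why: Davis oxidation of the potassium enolate. The oxaziridine should approach C9 axially from the α face, anti to the 10β-methyl on the neighbouring carbon, so the new C–O bond is α and the ester stays β. C7 is now the only enolisable position of the ketone.

Step 15
Reactants: 18 α-hydroxy β-keto ester
Product: 19 19-{[tert-butyl(dimethyl)silyl]oxy}-12,13,14,15,16,17-hexanorlabdane-8β,9α,11-triol
Conditions: LiAlH4, THF, 0 °C
Reagents that add atoms: none
Why: Hydride reduction of ketone and ester; the primary silyl ether should survive at 0 °C. Hydride is expected on the α face of C8 (the β face is screened by the axial C20 methyl), giving the 8β alcohol, a centre that step 22 erases.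

Step 16
Reactants: 19 triol
Product: 21 19-{[tert-butyl(dimethyl)silyl]oxy}-9α,11-epoxy-12,13,14,15,16,17-hexanorlabdan-8β-ol, via C11 tosylate 20 (not isolated)
Conditions: TsCl, Et3N, DMAP (cat.), CH2Cl2, 0 °C to rt; then DBU, 40 °C
Reagents that add atoms: none
Why: Sulfonylation should select the primary C11 hydroxyl over the axial secondary and the tertiary ones, and the C9 oxygen then displaces the tosylate (3-exo-tet) with the C9–O bond kept α. An amidine base in an aprotic solvent is used instead of an alkoxide so that migration of the epoxide toward the trans 8β-hydroxyl (Payne rearrangement) is not encouraged.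

Step 17
Reactants: 22 furan-3-ylmethanol
Product: 23 3-(chloromethyl)furan
Conditions: SOCl2, pyridine, Et2O, 0 °C
Reagents that add atoms: thionyl chloride, ClS(Cl)=O
Why: Chlorodehydroxylation through the chlorosulfite; the volatile, labile chloride is used at once.

Step 18
Reactants: 21 spiro epoxide; 23 3-(chloromethyl)furan
Product: 25 19-{[tert-butyl(dimethyl)silyl]oxy}-15,16-epoxy-17-norlabda-13(16),14-diene-8β,9α-diol, via furan-3-ylmethylmagnesium chloride 24 (not isolated)
Conditions: Mg, THF, 0 °C; then CuI (cat.), 21, THF, −30 °C to 0 °C; aq. NH4Cl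
Reagents that add atoms: none
Why: Copper-catalysed SN2 opening of the 1,1-disubstituted epoxide by the Grignard reagent at the unsubstituted C11 forms C11–C12 and frees the tertiary 9α-hydroxyl with retention. One more equivalent of reagent is consumed by the C8 hydroxyl, and copper catalysis should favour coupling through the exocyclic carbon of the furylmethyl unit.

Step 19
Reactants: 25 furan diol
Product: 26 19-{[tert-butyl(dimethyl)silyl]oxy}-8β,9α,16-trihydroxy-17-norlabd-13-en-15,16-olide (both C16 epimers)
Conditions: O2, visible light, tetraphenylporphyrin (cat.), i-Pr2NEt, CH2Cl2, −78 °C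
Reagents that add atoms: dioxygen, O=O
Why: [4+2] Addition of singlet oxygen to the furan, then base-induced fragmentation of the endoperoxide (Kornblum–DeLaMare type). The hindered amine removes the more accessible C15 proton, so the carbonyl should end at C15 and the lactol at C16 next to the substituted carbon.

Step 20
Reactants: 26 hydroxybutenolide
Product: 27 19-{[tert-butyl(dimethyl)silyl]oxy}-8β,9α-dihydroxy-17-norlabd-13-en-15,16-olide
Conditions: NaBH4, EtOH, 0 °C; then 1 M HCl
Reagents that add atoms: none
Why: Borohydride reduces the ring-opened aldehyde form of the lactol, and acidification closes the γ-hydroxy acid to the butenolide. During the basic phase the acceptor is a carboxylate, so conjugate addition of the hydroxyls is not expected.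

Step 21
Reactants: 27 butenolide silyl ether
Product: 28 8β,9α,19-trihydroxy-17-norlabd-13-en-15,16-olide
Conditions: HF·pyridine, pyridine, THF, 0 °C to rt
Reagents that add atoms: none
Why: Buffered fluoride cleavage of the primary silyl ether; the butenolide and the diol should be unaffected.

Step 22
Reactants: 28 triol
Product: 29 9α-hydroxy-8-oxo-17-norlabd-13-en-15,16-olid-19-oic acid
Conditions: CrO3, H2SO4, H2O, acetone, 0 °C
Reagents that add atoms: water, O
Why: Jones oxidation takes the neopentyl primary alcohol to the acid through the aldehyde hydrate and the axial C8 alcohol to the ketone in one operation. The 8β,9α-diol is trans-diaxial and cannot form the cyclic chromate needed for glycol cleavage; the tertiary alcohol and the butenolide are inert.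

Step 23
Reactants: 29 keto acid
Product: 30 (13S)-9α,13-epoxy-8-oxo-17-norlabdan-15,16-olid-19-oic acid
Conditions: DBU, CH2Cl2, rt; then dilute HCl
Reagents that add atoms: none
Why: Intramolecular oxa-Michael addition (5-exo-trig) of the tertiary C9 oxygen to the β-carbon C13 of the butenolide. With C8 as a ketone this is the only hydroxyl, so only the oxolane can form. The addition is reversible, so C13 is set under thermodynamic control with no strong intrinsic bias expected; an unwanted C13 epimer can be separated and resubjected to the base.

Step 24
Reactants: 30 spiro keto acid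
Product: 32 (13S)-9α,13-epoxy-8-oxo-17-norlabdane-19,6β:15,16-diolide, via enone acid 31 (not isolated)
Conditions: IBX, DMSO, 70 °C
Reagents that add atoms: none
Why: IBX dehydrogenation of the ketone. Only C7 carries α-hydrogens, so the C6=C7 enone should form regiospecifically. The axial C19 carboxylic acid, held over the β face of C6, then adds (5-exo-trig oxa-Michael) in the acidic medium, which fixes the C6 oxygen as β because the tether reaches no other face.

Step 25
Reactants: 32 keto dilactone
Product: 33 (13S)-9α,13-epoxy-8β-hydroxylabdane-19,6β:15,16-diolide (target)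
Conditions: MeLi, CeCl3, THF, −78 °C; then AcOH
Reagents that add atoms: methyllithium, [Li]C
Why: Organocerium addition. The reagent is strongly nucleophilic but weakly basic, so at −78 °C the ketone should react before the two lactones and before enolisation (which would expel the C6 carboxylate or open the oxolane). Attack is from the equatorial α direction because the β face of C8 is blocked by the syn-axial C20 methyl and C6–O bond, giving the axial 8β-hydroxyl and the equatorial 8α-methyl.

## Compound list

1 | geraniol, (2E)-3,7-dimethylocta-2,6-dien-1-ol | CC(C)=CCC/C(C)=C/CO | starting material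
2 | geranyl 4-methoxybenzyl ether | CC(C)=CCC/C(C)=C/COCc1ccc(OC)cc1 | intermediate
3 | 2-[(3E)-5-[(4-methoxybenzyl)oxy]-3-methylpent-3-en-1-yl]-3,3-dimethyloxirane (racemic) | CC1(C)OC1CC/C(C)=C/COCc1ccc(OC)cc1 | intermediate
4 | (4E)-6-[(4-methoxybenzyl)oxy]-4-methylhex-4-enal | O=CCC/C(C)=C/COCc1ccc(OC)cc1 | intermediate
5 | methyl 2-[bis(2,2,2-trifluoroethoxy)phosphoryl]propanoate | COC(=O)C(C)P(=O)(OCC(F)(F)F)OCC(F)(F)F | starting material
6 | methyl (2Z,6E)-8-[(4-methoxybenzyl)oxy]-2,6-dimethylocta-2,6-dienoate | COC(=O)/C(C)=C\CC/C(C)=C/COCc1ccc(OC)cc1 | intermediate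
7 | (2Z,6E)-8-[(4-methoxybenzyl)oxy]-2,6-dimethylocta-2,6-dien-1-ol | OC/C(C)=C\CC/C(C)=C/COCc1ccc(OC)cc1 | intermediate
8 | [(2R,3S)-3-[(3E)-5-[(4-methoxybenzyl)oxy]-3-methylpent-3-en-1-yl]-2-methyloxiran-2-yl]methanol | COc1ccc(COC/C=C(\C)CC[C@@H]2O[C@]2(C)CO)cc1 | intermediate
9 | tert-butyldimethylsilyl ether of 8 | COc1ccc(COC/C=C(\C)CC[C@@H]2O[C@]2(C)CO[Si](C)(C)C(C)(C)C)cc1 | intermediate
10 | (2E)-5-[(2S,3R)-3-({[tert-butyl(dimethyl)silyl]oxy}methyl)-3-methyloxiran-2-yl]-3-methylpent-2-en-1-ol | OC/C=C(\C)CC[C@@H]1O[C@]1(C)CO[Si](C)(C)C(C)(C)C | intermediate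
11 | methanesulfonate of 10 | CS(=O)(=O)OC/C=C(\C)CC[C@@H]1O[C@]1(C)CO[Si](C)(C)C(C)(C)C | intermediate (not isolated)
12 | {[(2R,3S)-3-[(3E)-5-bromo-3-methylpent-3-en-1-yl]-2-methyloxiran-2-yl]methoxy}(tert-butyl)dimethylsilane | BrC/C=C(\C)CC[C@@H]1O[C@]1(C)CO[Si](C)(C)C(C)(C)C | intermediate
13 | methyl acetoacetate | COC(=O)CC(C)=O | starting material
14 | methyl (6E)-9-[(2S,3R)-3-({[tert-butyl(dimethyl)silyl]oxy}methyl)-3-methyloxiran-2-yl]-7-methyl-3-oxonon-6-enoate | COC(=O)CC(=O)CC/C=C(\C)CC[C@@H]1O[C@]1(C)CO[Si](C)(C)C(C)(C)C | intermediate
15 | methyl 19-(tert-butyldimethylsilyloxy)-3β-hydroxy-8-oxo-12,13,14,15,16,17-hexanorlabdan-11-oate | O=C1CC[C@H]2[C@@](C)(CO[Si](C)(C)C(C)(C)C)[C@@H](O)CC[C@]2(C)[C@H]1C(=O)OC | intermediate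
16 | 3-O-(imidazol-1-ylcarbonothioyl) derivative of 15 | O=C1CC[C@H]2[C@@](C)(CO[Si](C)(C)C(C)(C)C)[C@@H](OC(=S)n3ccnc3)CC[C@]2(C)[C@H]1C(=O)OC | intermediate
17 | methyl 19-(tert-butyldimethylsilyloxy)-8-oxo-12,13,14,15,16,17-hexanorlabdan-11-oate | O=C1CC[C@H]2[C@@](C)(CO[Si](C)(C)C(C)(C)C)CCC[C@]2(C)[C@H]1C(=O)OC | intermediate
18 | methyl 19-(tert-butyldimethylsilyloxy)-9α-hydroxy-8-oxo-12,13,14,15,16,17-hexanorlabdan-11-oate | O=C1CC[C@H]2[C@@](C)(CO[Si](C)(C)C(C)(C)C)CCC[C@]2(C)[C@@]1(O)C(=O)OC | intermediate
19 | 19-(tert-butyldimethylsilyloxy)-12,13,14,15,16,17-hexanorlabdane-8β,9α,11-triol | O[C@H]1CC[C@H]2[C@@](C)(CO[Si](C)(C)C(C)(C)C)CCC[C@]2(C)[C@@]1(O)CO | intermediate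
20 | 11-O-(4-methylbenzenesulfonyl) derivative of 19 | O[C@H]1CC[C@H]2[C@@](C)(CO[Si](C)(C)C(C)(C)C)CCC[C@]2(C)[C@@]1(O)COS(=O)(=O)c1ccc(C)cc1 | intermediate (not isolated)
21 | 19-(tert-butyldimethylsilyloxy)-9α,11-epoxy-12,13,14,15,16,17-hexanorlabdan-8β-ol | O[C@H]1CC[C@H]2[C@@](C)(CO[Si](C)(C)C(C)(C)C)CCC[C@]2(C)[C@@]13CO3 | intermediate
22 | furan-3-ylmethanol | OCc1ccoc1 | starting material
23 | 3-(chloromethyl)furan | ClCc1ccoc1 | intermediate
24 | furan-3-ylmethylmagnesium chloride | Cl[Mg]Cc1ccoc1 | intermediate (not isolated)
25 | 19-(tert-butyldimethylsilyloxy)-15,16-epoxy-17-norlabda-13(16),14-diene-8β,9α-diol | O[C@H]1CC[C@H]2[C@@](C)(CO[Si](C)(C)C(C)(C)C)CCC[C@]2(C)[C@@]1(O)CCc1ccoc1 | intermediate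
26 | 19-(tert-butyldimethylsilyloxy)-8β,9α,16-trihydroxy-17-norlabd-13-en-15,16-olide (C16 epimers) | O[C@H]1CC[C@H]2[C@@](C)(CO[Si](C)(C)C(C)(C)C)CCC[C@]2(C)[C@@]1(O)CCC3=CC(=O)OC3O | intermediate
27 | 19-(tert-butyldimethylsilyloxy)-8β,9α-dihydroxy-17-norlabd-13-en-15,16-olide | O[C@H]1CC[C@H]2[C@@](C)(CO[Si](C)(C)C(C)(C)C)CCC[C@]2(C)[C@@]1(O)CCC3=CC(=O)OC3 | intermediate
28 | 8β,9α,19-trihydroxy-17-norlabd-13-en-15,16-olide | O[C@H]1CC[C@H]2[C@@](C)(CO)CCC[C@]2(C)[C@@]1(O)CCC3=CC(=O)OC3 | intermediate
29 | 9α-hydroxy-8-oxo-17-norlabd-13-en-15,16-olid-19-oic acid | O=C1CC[C@H]2[C@@](C)(C(=O)O)CCC[C@]2(C)[C@@]1(O)CCC3=CC(=O)OC3 | intermediate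
30 | (13S)-9α,13-epoxy-8-oxo-17-norlabdan-15,16-olid-19-oic acid | O=C1CC[C@H]2[C@@](C)(C(=O)O)CCC[C@]2(C)[C@@]13CC[C@]4(COC(=O)C4)O3 | intermediate
31 | (13S)-9α,13-epoxy-8-oxo-17-norlabd-6-en-15,16-olid-19-oic acid | O=C1C=C[C@H]2[C@@](C)(C(=O)O)CCC[C@]2(C)[C@@]13CC[C@]4(COC(=O)C4)O3 | intermediate (not isolated)
32 | (13S)-9α,13-epoxy-8-oxo-17-norlabdane-19,6β:15,16-diolide | O=C1C[C@H]2OC(=O)[C@@]3(C)CCC[C@@](C)([C@@H]23)[C@@]12CC[C@]1(COC(=O)C1)O2 | intermediate
33 | (13S)-9α,13-epoxy-8β-hydroxylabdane-19,6β:15,16-diolide | C[C@]1(O)C[C@H]2OC(=O)[C@@]3(C)CCC[C@@](C)([C@@H]23)[C@@]12CC[C@]1(COC(=O)C1)O2 | target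

## Step count and risk

Total step count: 25. Longest linear sequence: 24 steps from geraniol **1** (steps 1–16 and 18–25); step 17 is a one-step branch.

**Step 11 (key step).**
- Risk: the cascade may stop or go astray at its end. The C10 cation may lose a proton after ring A has closed, or the enolate may be alkylated on oxygen. In addition, the silyloxymethyl group withdraws electron density from C4, which slows ionisation there and gives hydride shift or attack at C3 more room.
- Fallback: from **14**, silylation (TBSOTf, Et3N, CH2Cl2, −78 °C) gives the silyl enol ether F1 of the β-keto ester. F1 is cyclised with MeAlCl2 or SnCl4 at −78 °C as a Mukaiyama-type termination. The neutral enol ether cannot quench the Lewis acid and reacts as a carbon nucleophile; loss of the silyl group from the oxocarbenium ion on work-up returns **15**.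

**Step 18.**
- Risk: the furylmethyl organometallic may couple through ring carbon C2 (allylic transposition). It may also react too slowly at the hindered epoxide terminus, leaving time for the magnesium alkoxide at C8 to shift the epoxide.
- Fallback: from **23**, displacement with PhSO2Na in DMF gives furan-3-ylmethyl phenyl sulfone F2. Its lithio derivative (n-BuLi, THF/DMPU, −78 °C to rt, with an extra equivalent for the C8 hydroxyl) opens **21** at C11 to give hydroxy sulfone F3, a mixture at C12. Reductive desulfonylation with Mg in MeOH returns **25**. Sulfone anions alkylate only at the stabilised carbon.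

**Step 23.**
- Risk: poor facial selection at C13. The two epimers differ only in which butanolide methylene faces C8, so the thermodynamic preference may be small or wrong. The base may also trigger α-ketol rearrangement of the C8/C9 ketol.
- Fallback: close the oxolane last, on the substitution pattern of the target. From **29**, IBX in DMSO gives enone acid F4, which lactonises to keto lactone F5 with the butenolide still open. MeLi/CeCl3 (one extra equivalent for the free C9 hydroxyl) gives diol F6. Catalytic DBU then closes F6 to **33**. No ketone is present at that stage, so the C6 lactone is safe from β-elimination, but the C8 hydroxyl becomes a competing nucleophile and the outcome rests on the relative stability of the isomers.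

**Step 24.**
- Risk: over-oxidation. After lactonisation the ketone again has C7 hydrogens and could be dehydrogenated a second time toward C6. Alternatively enolisation next to the spiro centre may be too slow, and warm DMSO could open the oxolane by β-elimination.
- Fallback: from **30**, acid-catalysed α-selenenylation (PhSeCl, EtOAc, rt) gives α-phenylselanyl ketone F7. Oxidation (H2O2, pyridine, CH2Cl2, 0 °C) and selenoxide syn-elimination give **31**, which closes to **32**. One selenium is introduced per enolisable position, so a second desaturation cannot occur.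

## Further compounds

F1 | step 11 | methyl (6E)-3-{[tert-butyl(dimethyl)silyl]oxy}-9-[(2S,3R)-3-({[tert-butyl(dimethyl)silyl]oxy}methyl)-3-methyloxiran-2-yl]-7-methylnona-2,6-dienoate (enol ether geometry not fixed) | COC(=O)C=C(O[Si](C)(C)C(C)(C)C)CC/C=C(\C)CC[C@@H]1O[C@]1(C)CO[Si](C)(C)C(C)(C)C
F2 | step 18 | 3-[(phenylsulfonyl)methyl]furan | O=S(=O)(Cc1ccoc1)c1ccccc1
F3 | step 18 | 19-(tert-butyldimethylsilyloxy)-15,16-epoxy-12-(phenylsulfonyl)-17-norlabda-13(16),14-diene-8β,9α-diol (C12 epimers) | O[C@H]1CC[C@H]2[C@@](C)(CO[Si](C)(C)C(C)(C)C)CCC[C@]2(C)[C@@]1(O)CC(c1ccoc1)S(=O)(=O)c1ccccc1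
F4 | step 23 | 9α-hydroxy-8-oxo-17-norlabda-6,13-dien-15,16-olid-19-oic acid | O=C1C=C[C@H]2[C@@](C)(C(=O)O)CCC[C@]2(C)[C@@]1(O)CCC1=CC(=O)OC1
F5 | step 23 | 9α-hydroxy-8-oxo-17-norlabd-13-ene-19,6β:15,16-diolide | O=C1C[C@H]2OC(=O)[C@@]3(C)CCC[C@@](C)([C@@H]23)[C@@]1(O)CCC1=CC(=O)OC1
F6 | step 23 | 8β,9α-dihydroxylabd-13-ene-19,6β:15,16-diolide | C[C@]1(O)C[C@H]2OC(=O)[C@@]3(C)CCC[C@@](C)([C@@H]23)[C@@]1(O)CCC1=CC(=O)OC1
F7 | step 24 | (13S)-9α,13-epoxy-8-oxo-7-(phenylselanyl)-17-norlabdan-15,16-olid-19-oic acid (C7 epimers) | O=C1C([Se]c5ccccc5)C[C@H]2[C@@](C)(C(=O)O)CCC[C@]2(C)[C@@]13CC[C@]4(COC(=O)C4)O3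
A1 | alternative 1 | (13S)-9α,13-epoxy-8-oxo-17-norlabdane-19,6β:15,16-diolide | O=C1C[C@H]2OC(=O)[C@@]3(C)CCC[C@@](C)([C@@H]23)[C@@]12CC[C@]1(COC(=O)C1)O2
A2 | alternative 1 | 9α,13-epoxy-8-oxo-14,15,17-trinorlabdan-19,6β-olid-16-yl diazoacetate | O=C1C[C@H]2OC(=O)[C@@]3(C)CCC[C@@](C)([C@@H]23)[C@@]12CC[C@H](COC(=O)C=[N+]=[N-])O2
A3 | alternative 2 | 15,16-epoxy-9α-hydroxy-8-oxo-17-norlabda-13(16),14-dien-19,6β-olide | O=C1C[C@H]2OC(=O)[C@@]3(C)CCC[C@@](C)([C@@H]23)[C@@]1(O)CCc1ccoc1
A4 | alternative 2 | 15,16-epoxy-8,9-dioxo-8,9-seco-17-norlabda-13(16),14-dien-19,6β-olide | O=CC[C@H]1OC(=O)[C@@]2(C)CCC[C@@](C)([C@@H]12)C(=O)CCc1ccoc1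
A5 | alternative 3 | methyl (13S)-9α,13-epoxy-8-oxo-17-norlabda-5(10),6-dien-15,16-olid-19-oate | O=C1C=CC([C@@]2(C)C(=O)OC)=C(CCC2)[C@@]13CC[C@]1(COC(=O)C1)O3
A6 | alternative 3 | methyl 8,13-dihydroxy-17-norlabda-5(10),6,8-trien-15,16-olid-19-oate | Oc1ccc2c(c1CC[C@@]1(O)COC(=O)C1)CCC[C@]2(C)C(=O)OC
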